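## Analysis of the target

The target is a tetracycle. Ring A (C1 to C6) is a pentasubstituted benzene with OMe on C1 and H on C2. It is fused through the C3 oxygen and C4 to a 2,2-dimethyl-2H-pyran (C12=C13, C14) and through C5 and C6 to a cyclopentane (C7, C8, C9). That cyclopentane shares the C8–C9 bond with a cyclobutane (C8, C9, C10, C11).

There are three stereocentres, C8 (S), C9 (R) and C10 (S). The four/five ring fusion at C8/C9 can only be cis, so the real problem is the pair C9/C10: ring A on C9 and catechol ring B on C10 are trans, and the absolute sense must be set.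

The sensitive groups are the free catechol (oxidation), the chromene double bond (acid, electrophiles, hydrogenation), a cyclobutane flanked by two benzylic carbons, and one aryl methyl ether that must outlive the unmasking of three other phenols.

The synthesis is hard for two reasons. The cyclobutane is crowded, with quaternary C11 next to both C8 and C10. Ring A needs regiocontrol (OMe on C1 against the pyran oxygen on C3, C4 against C6).

The strategy rests on two features. C11 is a non-stereogenic gem-dimethyl carbon, and C8 is the α-carbon of the C7 carbon. C8 can therefore be a malonate carbon and C11 the β-carbon of an alkylidene malonate. The cyclobutane is then closed last, at C8–C9, by displacement at benzylic C9 in an open chain whose C9/C10 pair is set by acyclic stereocontrol.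

## Retrosynthetic reasoning

**23 from 22.** The O–C14 bond of the pyran and the three benzyl ethers are cut together. Chromene and catechol are the most fragile parts, so they appear in the last operation. The forward step must cleave aryl benzyl ethers but not the C1 methyl ether, and let the freed C3 phenol close onto the tertiary allylic carbon.

**22 from 21, and 21 from 19 and 20.** The C4–C12 bond is cut. The halogen that blocks C4 during ring closure is also the coupling handle, and the four-carbon alkynol 20 brings C12 to C14 with the carbinol in place. Semi-hydrogenation fixes the Z geometry that puts C14 next to the C3 oxygen. The coupling has to work at a bromide flanked on both sides.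

**19 from 18.** The C7 methylene comes from a ketone. The ketone is the trace of the ring closure and sits ortho and para to two ring oxygens, so an ionic reduction is enough.

**18 from 16 by way of 17.** The C6–C7 bond is cut (acylation of ring A). C6 is ortho to OMe and para to the benzyloxy group, and the other ortho position, C4, carries bromine. Because C8 holds two carboxyl groups, one is cis to ring A whatever happens; the other is lost by decarboxylation, and C8 then has no choice but the cis fusion.

**16 from 15.** Only the ester methyl groups are removed. The carbonyl carbons are shielded by C11 and ring A, so the cleavage is planned at the methyl carbons and not at the carbonyls.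

**15 from 14.** The C8–C9 bond is cut. This is the only ring bond of the cyclobutane that joins a stabilised carbanion (C8) to a carbon that can carry a leaving group and a defined configuration (C9). Closure is a stereospecific substitution with inversion, so the trans aryl pair of 15 is decided by the configuration of C9 in 14.

**14 from 13, and 13 from 12.** The C9–Br bond is traced to a C9–OH of opposite configuration, and the carbinol to the ketone. Hydride adds to 12 anti to the bulky C11 branch (Felkin–Anh), which gives the 4R alcohol 13 from the 3S ketone. This alcohol has the wrong configuration for direct oxygen activation, so the leaving group is put in with inversion. A chiral transfer-hydrogenation catalyst that favours the same face picks the 3S ketone out of the racemate, and this sets the absolute configuration.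

**12 from 9 and 10 by way of 11.** The C10–C11 bond is cut between a ketone α-carbon and the β-carbon of alkylidene malonate 10. This one bond brings in C11 with both methyl groups and C8 with both carboxyl groups. The forward step has to make a quaternary carbon next to a tertiary one, hence a Lewis-acid-driven, irreversible addition of silyl enol ether 11.

**9 from 8, and 8 from 5 and 6 by way of 7.** The C9–C10 bond is cut between an aryl aldehyde and a benzyl organometallic; oxidation then gives the ketone.

**5 from 3, 3 from 2, 2 from 1.** The C4–Br bond is the last cut. In 1 the hydroxyl would direct bromine to the wrong ortho/para positions, and a benzyl ether would not discriminate. As the acetate 2 it is a weak donor, so the methoxy group sends bromine to its para position, which is C4.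

## Alternatives that were turned down

**Alternative 1:** The cyclopentane is cut at C5–C9, C7–C8 and C6–C7, leading back to the chromenyl triflate A2, the enantioenriched cyclobutene A3 and a one-carbon carbonyl source.

- Forward step: a palladium–phosphine catalyst under carbonylative conditions adds the aryl group of A2 and the metal syn across C8=C9 of A3, inserts the carbonyl unit and closes onto C6 to give indanone A1.
- For it: it is the most convergent plan; the cis fusion follows from syn addition, the trans aryl pair from attack anti to ring B, and no syn β-hydrogen is available for elimination. On step count it is clearly stronger than the chosen route.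
- Against it: A3 is itself an enantiopure cyclobutane that has to be made. Regiochemistry of insertion into an unsymmetrical cyclobutene (aryl to C9, metal to C8 next to quaternary C11) is not assured. The chromene double bond of A2 can compete as insertion partner. The C7 ketone of A1 must then be removed without acid.
- Comparison: the chosen route spends more steps but gives every stereocentre a defined origin and a stereospecific ring closure.

**Alternative 2:** Ring A is cut at C1–C2, C3–C4 and C5–C6, leading back to triyne A5.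

- Forward step: a cationic rhodium–bisphosphine catalyst cyclotrimerises A5, closing ring A, the five-membered ring and the pyran ring together to give the silylated chromanol A4.
- For it: all three alkynes are tethered, so the substitution pattern of ring A is fixed with no halogenation or directing-group question. On that point it is stronger than the chosen route.
- Against it: the cyclobutane with all three stereocentres and two alkynyl arms must already exist, so the hard part is only moved earlier. A5 needs a 1-methoxyalkyne and an ethynyl ether of a tertiary alcohol, both labile. The extra stereocentre at C12 costs desilylation and dehydration afterwards.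
- Comparison: the chosen route builds the cyclobutane from an acyclic chain and uses ordinary arene chemistry.

**Alternative 3:** Ring A is cut at C1–C6 and C4–C5, leading back to the bicyclic α-bromo enone A7 and the oxygenated diene A8.

- Forward step: Diels–Alder addition followed by dehydrobromination, loss of one methoxy group and desilylation gives the aromatised indanone A6 with OMe on C1, OH on C3 and a prenyl group on C4.
- For it: the diene places every substituent of ring A, so regiochemistry is unambiguous and again better than in the chosen route; the C7 carbonyl is present from the start.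
- Against it: A7 carries the three contiguous stereocentres and needs its own enantioselective cyclobutane synthesis. A8 is hydrolytically fragile. The ortho-prenyl phenol must be oxidised to the chromene beside electron-rich benzyl ethers, and C7 deoxygenated beside an acid-sensitive alkene.
- Comparison: the chosen route sets C9/C10 in the open chain, and every building block can be bought.

Key step: step 9

Remark: 3,4-bis(benzyloxy)benzyl chloride 6 is treated as a purchasable compound, and racemic compounds are written with the undefined centre left open in the SMILES.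

## Route

Step 1
Reactants: 1 3-hydroxy-5-methoxybenzaldehyde
Product: 2 3-formyl-5-methoxyphenyl acetate
Conditions: Ac2O, pyridine, DMAP (cat.), CH2Cl2, 0 °C to rt
Reagents that add atoms: acetic anhydride, CC(=O)OC(C)=O
Why: O-Acetylation of the phenol; the acetate turns the stronger donor into a weak one, so that the methoxy group alone directs the next substitution.

Step 2
Reactants: 2 3-formyl-5-methoxyphenyl acetate
Product: 3 2-bromo-3-formyl-5-methoxyphenyl acetate
Conditions: Br2, NaOAc, AcOH, rt
Reagents that add atoms: bromine, BrBr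
Why: Electrophilic aromatic bromination; the position para to OMe (between the formyl and acetoxy carbons, the later C4) is the most activated, as in the known bromination of 3-methoxybenzaldehyde to its 2-bromo derivative.

Step 3
Reactants: 3 2-bromo-3-formyl-5-methoxyphenyl acetate
Product: 5 3-(benzyloxy)-2-bromo-5-methoxybenzaldehyde, via 2-bromo-3-hydroxy-5-methoxybenzaldehyde 4 (not isolated)
Conditions: K2CO3, MeOH, 0 °C to rt; evaporation; BnBr, DMF, rt
Reagents that add atoms: benzyl bromide, BrCc1ccccc1
Why: Methanolysis of the aryl acetate and Williamson benzylation of the phenoxide in one flask; the benzyl ether lasts to the final step, where it falls together with those of ring B.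

Step 4
Reactants: 6 3,4-bis(benzyloxy)benzyl chloride; 5 3-(benzyloxy)-2-bromo-5-methoxybenzaldehyde
Product: 8 rac-1-[3-(benzyloxy)-2-bromo-5-methoxyphenyl]-2-[3,4-bis(benzyloxy)phenyl]ethan-1-ol, via [3,4-bis(benzyloxy)benzyl]magnesium chloride 7 (not isolated)
Conditions: Mg, THF, 0 °C (slow addition of 6); then 5, −78 to 0 °C; aq. NH4Cl
Reagents that add atoms: none
Why: Grignard addition of a benzylic magnesium chloride to an aromatic aldehyde forms C9–C10; at low temperature the aryl bromide does not exchange, and the carbinol centre may stay racemic because it is oxidised next.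

Step 5
Reactants: 8 rac-1-[3-(benzyloxy)-2-bromo-5-methoxyphenyl]-2-[3,4-bis(benzyloxy)phenyl]ethan-1-ol
Product: 9 1-[3-(benzyloxy)-2-bromo-5-methoxyphenyl]-2-[3,4-bis(benzyloxy)phenyl]ethan-1-one
Conditions: Dess–Martin periodinane, NaHCO3, CH2Cl2, rt
Reagents that add atoms: none
Why: Dess–Martin oxidation of a secondary benzylic alcohol to the deoxybenzoin under buffered conditions that spare benzyl ethers and the aryl bromide.

Step 6
Reactants: 9 1-[3-(benzyloxy)-2-bromo-5-methoxyphenyl]-2-[3,4-bis(benzyloxy)phenyl]ethan-1-one; 10 dimethyl 2-(propan-2-ylidene)propanedioate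
Product: 12 rac-dimethyl 2-[4-[3-(benzyloxy)-2-bromo-5-methoxyphenyl]-3-[3,4-bis(benzyloxy)phenyl]-2-methyl-4-oxobutan-2-yl]propanedioate, via trimethylsilyl enol ether 11 (not isolated)
Conditions: TMSOTf, Et3N, CH2Cl2, 0 °C; exchange to pentane, filtration; then 10, TiCl4, CH2Cl2, −78 to −40 °C
Reagents that add atoms: none
Why: Soft enolisation gives the (Z)-silyl enol ether, and TiCl4 chelates both ester carbonyls of 10 so that the enol ether adds to the tetrasubstituted β-carbon (Mukaiyama–Michael addition); this forms C10–C11 and quaternary C11 irreversibly, which a base-mediated Michael addition with its retro reaction would not guarantee, and C10 is formed racemic.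

Step 7
Reactants: 12 rac-dimethyl 2-[4-[3-(benzyloxy)-2-bromo-5-methoxyphenyl]-3-[3,4-bis(benzyloxy)phenyl]-2-methyl-4-oxobutan-2-yl]propanedioate
Product: 13 dimethyl 2-[(3S,4R)-4-[3-(benzyloxy)-2-bromo-5-methoxyphenyl]-3-[3,4-bis(benzyloxy)phenyl]-4-hydroxy-2-methylbutan-2-yl]propanedioate
Conditions: RuCl[(R,R)-TsDPEN](p-cymene) (2 mol %), HCO2H/Et3N (5:2), DMF, 30 °C, stopped near half conversion
Reagents that add atoms: none
Why: Noyori–Ikariya transfer hydrogenation run as a kinetic resolution: the (R,R)-catalyst delivers hydride to the face that gives the (R)-carbinol, and only in the (3S)-ketone is this also the Felkin–Anh face anti to the bulky C11 branch; the (3S)-enantiomer should therefore be reduced selectively to the (3S,4R)-alcohol (C9 set by catalyst and substrate together, C10 selected from the racemate) while the (3R)-ketone stays behind.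

Step 8
Reactants: 13 dimethyl 2-[(3S,4R)-4-[3-(benzyloxy)-2-bromo-5-methoxyphenyl]-3-[3,4-bis(benzyloxy)phenyl]-4-hydroxy-2-methylbutan-2-yl]propanedioate
Product: 14 dimethyl 2-[(3S,4S)-4-[3-(benzyloxy)-2-bromo-5-methoxyphenyl]-3-[3,4-bis(benzyloxy)phenyl]-4-bromo-2-methylbutan-2-yl]propanedioate
Conditions: PPh3, CBr4, CH2Cl2, 0 °C
Reagents that add atoms: carbon tetrabromide, BrC(Br)(Br)Br
Why: Appel bromination; bromide displaces the oxyphosphonium group from the rear (SN2) and so inverts C9 to the configuration the ring closure needs; ionisation is disfavoured because both alkoxy groups of ring A are meta to C9 and the ortho bromine withdraws electrons.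

Step 9
Reactants: 14 dimethyl 2-[(3S,4S)-4-[3-(benzyloxy)-2-bromo-5-methoxyphenyl]-3-[3,4-bis(benzyloxy)phenyl]-4-bromo-2-methylbutan-2-yl]propanedioate
Product: 15 dimethyl (2S,3R)-2-[3-(benzyloxy)-2-bromo-5-methoxyphenyl]-3-[3,4-bis(benzyloxy)phenyl]-4,4-dimethylcyclobutane-1,1-dicarboxylate
Conditions: NaH (1.05 equiv), THF/DMF (10:1), 0 °C, then 45 °C
Reagents that add atoms: none
Why: The base removes the only acidic proton, that on malonate carbon C8, and the sodium enolate attacks C9 from the side opposite bromide, forming C8–C9 with inversion. The closest known reaction type is the Perkin-type cycloalkylation of malonates that gives cyclobutane-1,1-dicarboxylates. The cyclobutane is closed in the 4-exo-tet mode. The one stereocentre changed, C9, is controlled by the stereospecific SN2 course and hence by the configuration set in step 8; together with the untouched C10 this places ring A trans to ring B, and C8 is not stereogenic in 15. The step needs C-alkylation to beat O-alkylation (a six-membered ketene acetal) and substitution to beat elimination to the stilbene. The soft bromide leaving group and a tightly paired sodium enolate in THF favour carbon. The gem-dimethyl group at C11 compresses the chain into the reactive rotamer. The electron-poor benzylic carbon does not ionise, and with one equivalent of base no free base remains to abstract the C10 proton.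

Step 10
Reactants: 15 dimethyl (2S,3R)-2-[3-(benzyloxy)-2-bromo-5-methoxyphenyl]-3-[3,4-bis(benzyloxy)phenyl]-4,4-dimethylcyclobutane-1,1-dicarboxylate
Product: 16 (2S,3R)-2-[3-(benzyloxy)-2-bromo-5-methoxyphenyl]-3-[3,4-bis(benzyloxy)phenyl]-4,4-dimethylcyclobutane-1,1-dicarboxylic acid
Conditions: NaSEt, DMF, 60 °C; then 1 M HCl, 0 °C
Reagents that add atoms: none
Why: SN2 dealkylation of both methyl esters by thiolate at the methyl carbon, the classical answer to esters whose carbonyl groups are shielded (here by C11 and ring A); aryl ethers and the aryl bromide are inert at this temperature and a disubstituted malonic acid does not decarboxylate in the cold.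

Step 11
Reactants: 16 (2S,3R)-2-[3-(benzyloxy)-2-bromo-5-methoxyphenyl]-3-[3,4-bis(benzyloxy)phenyl]-4,4-dimethylcyclobutane-1,1-dicarboxylic acid
Product: 18 (2S,2aS,7aS)-4-(benzyloxy)-2-[3,4-bis(benzyloxy)phenyl]-3-bromo-6-methoxy-1,1-dimethyl-1,2,2a,7a-tetrahydro-7H-cyclobuta[a]inden-7-one, via beta-keto acid 17 (not isolated)
Conditions: (CF3CO)2O, CF3CO2H (cat.), CH2Cl2, 0 °C to rt; then H2O/THF, 50 °C
Reagents that add atoms: none
Why: Intramolecular Friedel–Crafts acylation through the mixed trifluoroacetic anhydride: the carboxyl cis to ring A attacks C6, the only free position ortho to C5 (C4 carries bromine), activated by OMe (ortho) and OBn (para), while ring B is less electron-rich and could only close a bridged ring. The β-keto acid then decarboxylates through its enol, and protonation of C8 can only give the cis ring fusion, which sets C8; a ketene formed from the malonic anhydride would lead to the same product.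

Step 12
Reactants: 18 (2S,2aS,7aS)-4-(benzyloxy)-2-[3,4-bis(benzyloxy)phenyl]-3-bromo-6-methoxy-1,1-dimethyl-1,2,2a,7a-tetrahydro-7H-cyclobuta[a]inden-7-one
Product: 19 (2S,2aR,7aS)-4-(benzyloxy)-2-[3,4-bis(benzyloxy)phenyl]-3-bromo-6-methoxy-1,1-dimethyl-2,2a,7,7a-tetrahydro-1H-cyclobuta[a]indene
Conditions: Et3SiH, CF3CO2H, CH2Cl2, 0 °C to rt
Reagents that add atoms: none
Why: Ionic hydrogenation (protonation and hydride transfer from the silane, twice) of an aryl ketone whose benzylic cation is stabilised by the ortho methoxy and para benzyloxy groups; the same stabilisation keeps the cyclobutylcarbinyl cation from ring expansion, and no stereocentre is touched.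

Step 13
Reactants: 19 (2S,2aR,7aS)-4-(benzyloxy)-2-[3,4-bis(benzyloxy)phenyl]-3-bromo-6-methoxy-1,1-dimethyl-2,2a,7,7a-tetrahydro-1H-cyclobuta[a]indene; 20 2-methylbut-3-yn-2-ol
Product: 21 4-[(2S,2aR,7aS)-4-(benzyloxy)-2-[3,4-bis(benzyloxy)phenyl]-6-methoxy-1,1-dimethyl-2,2a,7,7a-tetrahydro-1H-cyclobuta[a]inden-3-yl]-2-methylbut-3-yn-2-ol
Conditions: PdCl2(MeCN)2 (3 mol %), XPhos (9 mol %), Cs2CO3, MeCN, 80 °C
Reagents that add atoms: none
Why: Copper-free Sonogashira coupling with a bulky electron-rich biarylphosphine, the catalyst class made for hindered, electron-rich aryl halides; the tertiary propargylic alcohol needs no protection.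

Step 14
Reactants: 21 4-[(2S,2aR,7aS)-4-(benzyloxy)-2-[3,4-bis(benzyloxy)phenyl]-6-methoxy-1,1-dimethyl-2,2a,7,7a-tetrahydro-1H-cyclobuta[a]inden-3-yl]-2-methylbut-3-yn-2-ol
Product: 22 (3Z)-4-[(2S,2aR,7aS)-4-(benzyloxy)-2-[3,4-bis(benzyloxy)phenyl]-6-methoxy-1,1-dimethyl-2,2a,7,7a-tetrahydro-1H-cyclobuta[a]inden-3-yl]-2-methylbut-3-en-2-ol
Conditions: H2 (1 atm), Pd/CaCO3 poisoned with Pb(OAc)2, quinoline, EtOAc, rt
Reagents that add atoms: none
Why: Lindlar semi-hydrogenation (syn addition of H2) gives the (Z)-alkene, which holds the tertiary carbinol next to the C3 oxygen; aryl benzyl ethers are not cleaved over the poisoned catalyst.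

Step 15
Reactants: 22 (3Z)-4-[(2S,2aR,7aS)-4-(benzyloxy)-2-[3,4-bis(benzyloxy)phenyl]-6-methoxy-1,1-dimethyl-2,2a,7,7a-tetrahydro-1H-cyclobuta[a]inden-3-yl]-2-methylbut-3-en-2-ol
Product: 23 target CNP0207533.1 (C8 S, C9 R, C10 S)
Conditions: BCl3, C6HMe5, CH2Cl2, −78 to −40 °C; MeOH, then aq. NaHCO3
Reagents that add atoms: none
Why: BCl3 with pentamethylbenzene as benzyl-cation trap cleaves the three aryl benzyl ethers at low temperature and leaves the aryl methyl ether; the same Lewis acid ionises the tertiary allylic alcohol, and the freed C3 oxygen closes the O–C14 bond (attack on the allyl cation, equivalent to oxa-6π closure of the ortho-quinone methide) to the 2,2-dimethyl-2H-chromene.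

## Compound list

1 | 3-hydroxy-5-methoxybenzaldehyde | COc1cc(O)cc(C=O)c1 | starting material
2 | 3-formyl-5-methoxyphenyl acetate | COc1cc(OC(C)=O)cc(C=O)c1 | intermediate
3 | 2-bromo-3-formyl-5-methoxyphenyl acetate | COc1cc(OC(C)=O)c(Br)c(C=O)c1 | intermediate
4 | 2-bromo-3-hydroxy-5-methoxybenzaldehyde (formed as its potassium salt) | COc1cc(O)c(Br)c(C=O)c1 | intermediate
5 | 3-(benzyloxy)-2-bromo-5-methoxybenzaldehyde | COc1cc(OCc2ccccc2)c(Br)c(C=O)c1 | intermediate
6 | 3,4-bis(benzyloxy)benzyl chloride | ClCc1ccc(OCc2ccccc2)c(OCc2ccccc2)c1 | starting material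
7 | [3,4-bis(benzyloxy)benzyl]magnesium chloride | Cl[Mg]Cc1ccc(OCc2ccccc2)c(OCc2ccccc2)c1 | intermediate
8 | rac-1-[3-(benzyloxy)-2-bromo-5-methoxyphenyl]-2-[3,4-bis(benzyloxy)phenyl]ethan-1-ol | COc1cc(OCc2ccccc2)c(Br)c(C(O)Cc2ccc(OCc3ccccc3)c(OCc3ccccc3)c2)c1 | intermediate
9 | 1-[3-(benzyloxy)-2-bromo-5-methoxyphenyl]-2-[3,4-bis(benzyloxy)phenyl]ethan-1-one | COc1cc(OCc2ccccc2)c(Br)c(C(=O)Cc2ccc(OCc3ccccc3)c(OCc3ccccc3)c2)c1 | intermediate
10 | dimethyl 2-(propan-2-ylidene)propanedioate | COC(=O)C(=C(C)C)C(=O)OC | starting material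
11 | {[(1Z)-1-[3-(benzyloxy)-2-bromo-5-methoxyphenyl]-2-[3,4-bis(benzyloxy)phenyl]ethenyl]oxy}trimethylsilane | C[Si](C)(C)O/C(c1cc(OC)cc(OCc2ccccc2)c1Br)=C\c1ccc(OCc2ccccc2)c(OCc2ccccc2)c1 | intermediate
12 | rac-dimethyl 2-[4-[3-(benzyloxy)-2-bromo-5-methoxyphenyl]-3-[3,4-bis(benzyloxy)phenyl]-2-methyl-4-oxobutan-2-yl]propanedioate | COC(=O)C(C(=O)OC)C(C)(C)C(c1ccc(OCc2ccccc2)c(OCc2ccccc2)c1)C(=O)c1cc(OC)cc(OCc2ccccc2)c1Br | intermediate
13 | dimethyl 2-[(3S,4R)-4-[3-(benzyloxy)-2-bromo-5-methoxyphenyl]-3-[3,4-bis(benzyloxy)phenyl]-4-hydroxy-2-methylbutan-2-yl]propanedioate | COC(=O)C(C(=O)OC)C(C)(C)[C@@H](c1ccc(OCc2ccccc2)c(OCc2ccccc2)c1)[C@@H](O)c1cc(OC)cc(OCc2ccccc2)c1Br | intermediate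
14 | dimethyl 2-[(3S,4S)-4-[3-(benzyloxy)-2-bromo-5-methoxyphenyl]-3-[3,4-bis(benzyloxy)phenyl]-4-bromo-2-methylbutan-2-yl]propanedioate | COC(=O)C(C(=O)OC)C(C)(C)[C@@H](c1ccc(OCc2ccccc2)c(OCc2ccccc2)c1)[C@H](Br)c1cc(OC)cc(OCc2ccccc2)c1Br | intermediate
15 | dimethyl (2S,3R)-2-[3-(benzyloxy)-2-bromo-5-methoxyphenyl]-3-[3,4-bis(benzyloxy)phenyl]-4,4-dimethylcyclobutane-1,1-dicarboxylate | COC(=O)C1(C(=O)OC)[C@@H](c2cc(OC)cc(OCc3ccccc3)c2Br)[C@H](c2ccc(OCc3ccccc3)c(OCc3ccccc3)c2)C1(C)C | intermediate
16 | (2S,3R)-2-[3-(benzyloxy)-2-bromo-5-methoxyphenyl]-3-[3,4-bis(benzyloxy)phenyl]-4,4-dimethylcyclobutane-1,1-dicarboxylic acid | OC(=O)C1(C(=O)O)[C@@H](c2cc(OC)cc(OCc3ccccc3)c2Br)[C@H](c2ccc(OCc3ccccc3)c(OCc3ccccc3)c2)C1(C)C | intermediate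
17 | (2R,2aS,7aR)-4-(benzyloxy)-2-[3,4-bis(benzyloxy)phenyl]-3-bromo-6-methoxy-1,1-dimethyl-7-oxo-1,2,2a,7-tetrahydro-7aH-cyclobuta[a]indene-7a-carboxylic acid | COc1cc(OCc4ccccc4)c(Br)c2c1C(=O)[C@@]1(C(=O)O)[C@@H]2[C@H](c2ccc(OCc3ccccc3)c(OCc3ccccc3)c2)C1(C)C | intermediate
18 | (2S,2aS,7aS)-4-(benzyloxy)-2-[3,4-bis(benzyloxy)phenyl]-3-bromo-6-methoxy-1,1-dimethyl-1,2,2a,7a-tetrahydro-7H-cyclobuta[a]inden-7-one | COc1cc(OCc4ccccc4)c(Br)c2c1C(=O)[C@H]1[C@@H]2[C@H](c2ccc(OCc3ccccc3)c(OCc3ccccc3)c2)C1(C)C | intermediate
19 | (2S,2aR,7aS)-4-(benzyloxy)-2-[3,4-bis(benzyloxy)phenyl]-3-bromo-6-methoxy-1,1-dimethyl-2,2a,7,7a-tetrahydro-1H-cyclobuta[a]indene | COc1cc(OCc4ccccc4)c(Br)c2c1C[C@H]1[C@@H]2[C@H](c2ccc(OCc3ccccc3)c(OCc3ccccc3)c2)C1(C)C | intermediate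
20 | 2-methylbut-3-yn-2-ol | CC(C)(O)C#C | starting material
21 | 4-[(2S,2aR,7aS)-4-(benzyloxy)-2-[3,4-bis(benzyloxy)phenyl]-6-methoxy-1,1-dimethyl-2,2a,7,7a-tetrahydro-1H-cyclobuta[a]inden-3-yl]-2-methylbut-3-yn-2-ol | COc1cc(OCc4ccccc4)c(C#CC(C)(C)O)c2c1C[C@H]1[C@@H]2[C@H](c2ccc(OCc3ccccc3)c(OCc3ccccc3)c2)C1(C)C | intermediate
22 | (3Z)-4-[(2S,2aR,7aS)-4-(benzyloxy)-2-[3,4-bis(benzyloxy)phenyl]-6-methoxy-1,1-dimethyl-2,2a,7,7a-tetrahydro-1H-cyclobuta[a]inden-3-yl]-2-methylbut-3-en-2-ol | COc1cc(OCc4ccccc4)c(/C=C\C(C)(C)O)c2c1C[C@H]1[C@@H]2[C@H](c2ccc(OCc3ccccc3)c(OCc3ccccc3)c2)C1(C)C | intermediate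
23 | CNP0207533.1, the catechol with the cyclobuta-fused indane and the 2,2-dimethyl-2H-pyran on ring A (C8 S, C9 R, C10 S) | COc1cc2c(c3c1C[C@H]1[C@@H]3[C@H](c3ccc(O)c(O)c3)C1(C)C)C=CC(C)(C)O2 | target

## Step count and least certain steps

Total step count: 15. Longest linear sequence: 15 steps, from 1 to 23; compounds 6, 10 and 20 enter as purchased materials.

**Step 9 (key step).** The attacking carbon C8 is flanked by quaternary C11 and two ester groups. Ring closure through an ester oxygen to a six-membered ketene acetal, or base-induced loss of HBr across C9–C10, may therefore outrun the four-membered closure.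

Fallback, setting out from 12 and coming back at 18: one carboxyl is removed before ring closure, so that a slimmer secondary ester enolate, which alkylates at carbon, closes the ring.
- Krapcho dealkoxycarbonylation of 12 (LiCl, wet DMSO, 140 °C) gives the keto ester F1.
- The transfer hydrogenation of step 7 and the bromination of step 8 give the (4S,5R)-hydroxy ester F2 and the (4S,5S)-bromo ester F3.
- LiHMDS in THF (−78 to 0 °C) closes the cyclobutane by the same 4-exo-tet inversion and gives the cyclobutane monoester F4 as a pair of C8 epimers.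
- LiOH gives the cyclobutanecarboxylic acid F5.
- Trifluoroacetic anhydride with a trace of acid cyclises the epimer whose carboxyl is cis to ring A; the other epimer equilibrates through the enol or ketene of the mixed anhydride. The product is 18.

**Step 6.** Conjugate addition to a tetrasubstituted alkylidene malonate may stall, or benzyl ethers may be attacked by TiCl4 during a slow reaction.

Fallback, setting out from 9 and coming back at 12:
- The potassium enolate of 9 (KHMDS, THF, −78 °C) or enol ether 11 with catalytic Sc(OTf)3 is added to the far more electrophilic 2,2-dimethyl-5-(propan-2-ylidene)-1,3-dioxane-4,6-dione, giving the Meldrum's acid adduct F6.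
- Boiling methanol opens it to the malonic half ester F7.
- Trimethylsilyldiazomethane esterifies F7 to 12.

**Step 7.** The ruthenium hydride may not reach the crowded carbonyl group, or may not distinguish the two ketone enantiomers. Prolonged exposure may also let the δ-hydroxy ester lactonise. In any case half of 12 is not used; the recovered (3R)-ketone would have to be racemised by double deprotonation (KHMDS) and protonation.

Fallback, setting out from 12 and coming back at 13: NaBH4 with CeCl3 in MeOH at −40 °C reduces racemic 12 under Felkin–Anh control to the racemic anti alcohol. This is 13 together with its enantiomer, the (3R,4S)-alcohol F8; they are separated by preparative chromatography on a chiral stationary phase.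

**Step 8.** Rear-side attack of bromide on C9 is slowed by the branched C10. Participation of an ester carbonyl (lactone formation), loss of the C10 proton, or bromide exchange that scrambles C9 may compete.

Fallback, setting out from 12 and coming back at 15: no intermolecular substitution at C9 is used.
- Reagent-controlled reduction of racemic 12 with the Me-CBS oxazaborolidine of the appropriate handedness and BH3·SMe2 (THF, −20 °C) should give the 4S carbinol from both ketone enantiomers. These are the (3S,4S)-alcohol F9 and its diastereomer F8, which are separated on silica.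
- MsCl and Et3N (CH2Cl2, −20 °C) convert F9 with retention into the (3S,4S)-mesylate F10.
- NaH in THF closes F10 with a single inversion to 15.

**Step 15.** The allyl cation may be captured by pentamethylbenzene or chloride, or the chromene double bond may add HCl, before or after the ring closes.

Fallback, setting out from 19 and coming back at 23:
- The benzyl ethers are removed first, while no acid-sensitive group is present (BCl3, C6HMe5, −78 °C), giving the bromo triphenol F11.
- Heck reaction with 2-methylbut-3-en-2-ol (Pd(OAc)2, P(t-Bu)3·HBF4, Et3N, DMF, 90 °C) gives the (E)-allylic alcohol F12.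
- Warming F12 with catalytic pyridinium p-toluenesulfonate in toluene closes the chromene by way of the ortho-quinone methide and gives 23.

## Further compounds

F1 | step 9 | methyl (4RS)-5-[3-(benzyloxy)-2-bromo-5-methoxyphenyl]-4-[3,4-bis(benzyloxy)phenyl]-3,3-dimethyl-5-oxopentanoate | COC(=O)CC(C)(C)C(c1ccc(OCc2ccccc2)c(OCc2ccccc2)c1)C(=O)c1cc(OC)cc(OCc2ccccc2)c1Br
F2 | step 9 | methyl (4S,5R)-5-[3-(benzyloxy)-2-bromo-5-methoxyphenyl]-4-[3,4-bis(benzyloxy)phenyl]-5-hydroxy-3,3-dimethylpentanoate | COC(=O)CC(C)(C)[C@@H](c1ccc(OCc2ccccc2)c(OCc2ccccc2)c1)[C@@H](O)c1cc(OC)cc(OCc2ccccc2)c1Br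
F3 | step 9 | methyl (4S,5S)-5-[3-(benzyloxy)-2-bromo-5-methoxyphenyl]-4-[3,4-bis(benzyloxy)phenyl]-5-bromo-3,3-dimethylpentanoate | COC(=O)CC(C)(C)[C@@H](c1ccc(OCc2ccccc2)c(OCc2ccccc2)c1)[C@H](Br)c1cc(OC)cc(OCc2ccccc2)c1Br
F4 | step 9 | methyl (2S,3S)-2-[3-(benzyloxy)-2-bromo-5-methoxyphenyl]-3-[3,4-bis(benzyloxy)phenyl]-4,4-dimethylcyclobutane-1-carboxylate (both C1 epimers) | COC(=O)C1[C@@H](c2cc(OC)cc(OCc3ccccc3)c2Br)[C@H](c2ccc(OCc3ccccc3)c(OCc3ccccc3)c2)C1(C)C
F5 | step 9 | (2S,3S)-2-[3-(benzyloxy)-2-bromo-5-methoxyphenyl]-3-[3,4-bis(benzyloxy)phenyl]-4,4-dimethylcyclobutane-1-carboxylic acid (both C1 epimers) | OC(=O)C1[C@@H](c2cc(OC)cc(OCc3ccccc3)c2Br)[C@H](c2ccc(OCc3ccccc3)c(OCc3ccccc3)c2)C1(C)C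
F6 | step 6 | rac-5-[4-[3-(benzyloxy)-2-bromo-5-methoxyphenyl]-3-[3,4-bis(benzyloxy)phenyl]-2-methyl-4-oxobutan-2-yl]-2,2-dimethyl-1,3-dioxane-4,6-dione | CC1(C)OC(=O)C(C(=O)O1)C(C)(C)C(c1ccc(OCc2ccccc2)c(OCc2ccccc2)c1)C(=O)c1cc(OC)cc(OCc2ccccc2)c1Br
F7 | step 6 | 2-[4-[3-(benzyloxy)-2-bromo-5-methoxyphenyl]-3-[3,4-bis(benzyloxy)phenyl]-2-methyl-4-oxobutan-2-yl]-3-methoxy-3-oxopropanoic acid (racemic diastereomers) | COC(=O)C(C(=O)O)C(C)(C)C(c1ccc(OCc2ccccc2)c(OCc2ccccc2)c1)C(=O)c1cc(OC)cc(OCc2ccccc2)c1Br
F8 | step 7 | dimethyl 2-[(3R,4S)-4-[3-(benzyloxy)-2-bromo-5-methoxyphenyl]-3-[3,4-bis(benzyloxy)phenyl]-4-hydroxy-2-methylbutan-2-yl]propanedioate | COC(=O)C(C(=O)OC)C(C)(C)[C@H](c1ccc(OCc2ccccc2)c(OCc2ccccc2)c1)[C@H](O)c1cc(OC)cc(OCc2ccccc2)c1Br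
F9 | step 8 | dimethyl 2-[(3S,4S)-4-[3-(benzyloxy)-2-bromo-5-methoxyphenyl]-3-[3,4-bis(benzyloxy)phenyl]-4-hydroxy-2-methylbutan-2-yl]propanedioate | COC(=O)C(C(=O)OC)C(C)(C)[C@@H](c1ccc(OCc2ccccc2)c(OCc2ccccc2)c1)[C@H](O)c1cc(OC)cc(OCc2ccccc2)c1Br
F10 | step 8 | dimethyl 2-[(3S,4S)-4-[3-(benzyloxy)-2-bromo-5-methoxyphenyl]-3-[3,4-bis(benzyloxy)phenyl]-4-(methanesulfonyloxy)-2-methylbutan-2-yl]propanedioate | COC(=O)C(C(=O)OC)C(C)(C)[C@@H](c1ccc(OCc2ccccc2)c(OCc2ccccc2)c1)[C@H](OS(C)(=O)=O)c1cc(OC)cc(OCc2ccccc2)c1Br
F11 | step 15 | 4-[(2S,2aR,7aS)-3-bromo-4-hydroxy-6-methoxy-1,1-dimethyl-2,2a,7,7a-tetrahydro-1H-cyclobuta[a]inden-2-yl]benzene-1,2-diol | COc1cc(O)c(Br)c2c1C[C@H]1[C@@H]2[C@H](c2ccc(O)c(O)c2)C1(C)C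
F12 | step 15 | 4-[(2S,2aR,7aS)-4-hydroxy-3-[(1E)-3-hydroxy-3-methylbut-1-en-1-yl]-6-methoxy-1,1-dimethyl-2,2a,7,7a-tetrahydro-1H-cyclobuta[a]inden-2-yl]benzene-1,2-diol | COc1cc(O)c(/C=C/C(C)(C)O)c2c1C[C@H]1[C@@H]2[C@H](c2ccc(O)c(O)c2)C1(C)C
A1 | alternative 1 | C7-oxo tetracycle with the chromene in place and the catechol as its bis(methoxymethyl) ether | COc1cc2c(c3c1C(=O)[C@H]1[C@@H]3[C@H](c3ccc(OCOC)c(OCOC)c3)C1(C)C)C=CC(C)(C)O2
A2 | alternative 1 | 7-methoxy-2,2-dimethyl-2H-chromen-5-yl trifluoromethanesulfonate | COc1cc(OS(=O)(=O)C(F)(F)F)c2C=CC(C)(C)Oc2c1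
A3 | alternative 1 | (3S)-3-[3,4-bis(methoxymethoxy)phenyl]-4,4-dimethylcyclobut-1-ene | C1=C[C@H](c2ccc(OCOC)c(OCOC)c2)C1(C)C
A4 | alternative 2 | tert-butyldimethylsilyl ether of the C12-hydroxy chroman with the full skeleton and benzyl-protected catechol | COc1cc2c(c3c1C[C@H]1[C@@H]3[C@H](c3ccc(OCc4ccccc4)c(OCc4ccccc4)c3)C1(C)C)[C@@H](O[Si](C)(C)C(C)(C)C)CC(C)(C)O2
A5 | alternative 2 | cyclobutane triyne with a 3-methoxyprop-2-ynyl arm on C8 and a silyloxy-substituted alkynyl arm ending in an ethynyl ether on C9 | COC#CC[C@H]1[C@@H](C#C[C@@H](O[Si](C)(C)C(C)(C)C)CC(C)(C)OC#C)[C@H](c2ccc(OCc3ccccc3)c(OCc3ccccc3)c2)C1(C)C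
A6 | alternative 3 | tricyclic indanone with completed ring A, free C3 phenol and C4 prenyl group | COc1cc(O)c(CC=C(C)C)c2c1C(=O)[C@H]1[C@@H]2[C@H](c2ccc(OCc3ccccc3)c(OCc3ccccc3)c2)C1(C)C
A7 | alternative 3 | 6-[3,4-bis(benzyloxy)phenyl]-3-bromo-7,7-dimethylbicyclo[3.2.0]hept-3-en-2-one, configured as the target at C8, C9 and C10 | O=C1C(Br)=C[C@H]2[C@H](c3ccc(OCc4ccccc4)c(OCc4ccccc4)c3)C(C)(C)[C@@H]12
A8 | alternative 3 | [(1,1-dimethoxy-7-methylocta-1,3,6-trien-3-yl)oxy]trimethylsilane | COC(OC)=CC(O[Si](C)(C)C)=CCC=C(C)C
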